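## Retrosynthetic overview

- Target 30 ⇐ acetylation, desilylation and CBS reduction of macrocyclic enone 27 ⇐ Ni/Cr closure of the 14-membered carbocycle at C3–C4 (alkenyl iodide + aldehyde 25), with the α-methylene ε-lactone already in place.
- ε-Lactone ⇐ Claisen ring expansion: cyclic carbonate 16 (O–C12/O–C17, carrying an (E)-C16=C1 alkenyl group) is methylenated to a 2-methylene-1,3-dioxolane, whose [3,3] shift forms C1–C15, sets C1 and turns the five-membered ring into the seven-membered lactone.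
- Enabling feature: in the lactone ring O13–C14–C15–C1–C16–C17–C12, the O-bearing C12 and C1 are 1,4 to each other across C17–C16. One extra C17–O bond (cleaved in the key step) and a C16=C1 unsaturation (its transposed C16=C17 form is reduced afterwards) make this ring the retron of a dioxolane ketene acetal.
- Carbonate 16 ⇐ Boc-carbonate opening of epoxy alcohol 13 at C12 with inversion (sets C12–O, frees C11–OH) ⇐ alkenylzinc addition to epoxy aldehyde 9 ⇐ Sharpless epoxidation ⇐ nerol, which supplies C6–C12, C17, the C8 and C12 methyls and the (Z)-C7=C8 alkene.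
- Ring order: oxirane → 1,3-dioxolan-2-one (temporary) → oxepan-2-one (key step) → 14-membered carbocycle.

Key step: step 11

Remark (numbering): atom numbers are those of the target named as a 13-oxabicyclo[10.3.2]heptadecane. C1 is the ring CH bonded to C15, C2–C11 the ten-carbon bridge, C12 the O-bearing quaternary carbon, O13–C14(=O)–C15(=CH2) the lactone bridge, C16 (on C1) and C17 (on C12) the two-carbon bridge.

Remark (supply): nerol 1, Grignard solution 3 and silyl ether 10 are assumed to be purchased.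

## Route

Step 1
Reactants: 1 nerol
Product: 2 neryl chloride, (2Z)-1-chloro-3,7-dimethylocta-2,6-diene
Conditions: NCS, Me2S, CH2Cl2, −30 → 0 °C
Reagents that add atoms: N-chlorosuccinimide, O=C1CCC(=O)N1Cl
Why: Corey–Kim chlorination of a primary allylic alcohol proceeds by SN2 displacement of the alkoxysulfonium ion without allylic transposition, so the (Z) geometry of the future C7=C8 alkene is kept.

Step 2
Reactants: 2 neryl chloride; 3 prop-1-yn-1-ylmagnesium bromide
Product: 4 (5Z)-6,10-dimethylundeca-5,9-dien-2-yne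
Conditions: CuI (5 mol%), THF, 0 °C → rt
Reagents that add atoms: none
Why: Copper-catalysed coupling of an alkynyl Grignard reagent with a primary allylic chloride should give the skipped enyne by attack at the unsubstituted allylic terminus with retention of the alkene geometry.

Step 3
Reactants: 4 (5Z)-6,10-dimethylundeca-5,9-dien-2-yne
Product: 6 (2E,5Z)-2-iodo-6,10-dimethylundeca-2,5,9-triene, via alkenylzirconocene chloride 5 (not isolated)
Conditions: Cp2Zr(H)Cl (1.5 equiv), THF, 50 °C; then I2, 0 °C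
Reagents that add atoms: iodine, II
Why: Hydrozirconation of a 2-alkyne is a syn addition that, after equilibration with excess hydride, should place zirconium on the methyl-bearing carbon (C4), and iodinolysis with retention gives the (E)-2-iodoalkene; the trisubstituted alkenes are inert to the reagent.

Step 4
Reactants: 6 (2E,5Z)-2-iodo-6,10-dimethylundeca-2,5,9-triene
Product: 7 (2E,6Z,9E)-10-iodo-2,6-dimethylundeca-2,6,9-trien-1-ol
Conditions: SeO2 (cat.), t-BuOOH, salicylic acid (cat.), CH2Cl2, rt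
Reagents that add atoms: tert-butyl hydroperoxide, CC(C)(C)OO
Why: Allylic oxidation with SeO2 (ene reaction, then [2,3] shift) is selective for the (E)-methyl group of the terminal gem-dimethyl alkene of a polyprenyl chain and should give the (E)-allylic alcohol at C17.

Step 5
Reactants: 7 (2E,6Z,9E)-10-iodo-2,6-dimethylundeca-2,6,9-trien-1-ol
Product: 8 [(2R,3R)-3-[(3Z,6E)-7-iodo-3-methylocta-3,6-dien-1-yl]-2-methyloxiran-2-yl]methanol
Conditions: Ti(OiPr)4 (10 mol%), D-(−)-diisopropyl tartrate (12 mol%), t-BuOOH, 4 Å MS, CH2Cl2, −20 °C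
Reagents that add atoms: tert-butyl hydroperoxide, CC(C)(C)OO
Why: Sharpless asymmetric epoxidation touches only the allylic alcohol, and the D-(−)-tartrate should deliver oxygen to the face that gives the (2R,3R)-oxirane (C11 as in the target, C12 to be inverted in step 9).

Step 6
Reactants: 8 epoxy alcohol
Product: 9 (2S,3R)-3-[(3Z,6E)-7-iodo-3-methylocta-3,6-dien-1-yl]-2-methyloxirane-2-carbaldehyde
Conditions: TEMPO (10 mol%), PhI(OAc)2, CH2Cl2, rt
Reagents that add atoms: none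
Why: TEMPO/PhI(OAc)2 oxidation of a primary alcohol stops at the aldehyde and leaves the epoxide, alkenes and alkenyl iodide alone; the α-carbon is quaternary, so it cannot epimerise.

Step 7
Reactants: 9 epoxy aldehyde; 10 tert-butyl(but-3-yn-1-yloxy)dimethylsilane
Product: 13 (1S,2E)-5-[(tert-butyldimethylsilyl)oxy]-1-[(2R,3R)-3-[(3Z,6E)-7-iodo-3-methylocta-3,6-dien-1-yl]-2-methyloxiran-2-yl]pent-2-en-1-ol, via alkenylborane 11 (not isolated), via alkenylzinc 12 (not isolated)
Conditions: 10, Cy2BH, toluene, 0 °C → rt; Me2Zn, −78 °C; (−)-MIB (10 mol%), then 9, −20 → 0 °C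
Reagents that add atoms: none
Why: Hydroboration of the terminal alkyne, boron-to-zinc exchange and amino-alcohol-catalysed asymmetric alkenylzinc addition give the (E)-allylic alcohol; the C17 stereocentre is set by the ligand (−)-MIB, and a zinc chelate between the aldehyde and oxirane oxygens, attacked anti to the oxirane C–C bond, should favour the same (threo) isomer.

Step 8
Reactants: 13 epoxy allylic alcohol
Product: 14 tert-butyl (1S,2E)-5-[(tert-butyldimethylsilyl)oxy]-1-[(2S,3R)-3-[(3Z,6E)-7-iodo-3-methylocta-3,6-dien-1-yl]-2-methyloxiran-2-yl]pent-2-en-1-yl carbonate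
Conditions: Boc2O, DMAP (cat.), MeCN, rt
Reagents that add atoms: di-tert-butyl dicarbonate, CC(C)(C)OC(=O)OC(=O)OC(C)(C)C
Why: DMAP-catalysed acylation of the secondary allylic alcohol installs the carbonate that serves as the internal oxygen nucleophile; no stereocentre is touched (only the CIP label of the oxirane carbon changes).

Step 9
Reactants: 14 tert-butyl carbonate
Product: 15 (4R,5S)-5-[(1E)-4-[(tert-butyldimethylsilyl)oxy]but-1-en-1-yl]-4-[(1R,4Z,7E)-1-hydroxy-8-iodo-4-methylnona-4,7-dien-1-yl]-4-methyl-1,3-dioxolan-2-one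
Conditions: BF3·OEt2 (20 mol%), CH2Cl2, −40 °C
Reagents that add atoms: none
Why: Lewis-acid-promoted 5-exo opening of the epoxide by the carbonate carbonyl oxygen occurs at the proximal tertiary carbon C12 with inversion and loss of isobutene; this sets the C12–O bond of the target, frees C11–OH with its configuration untouched and places the alkenyl group and the C11 chain cis on the dioxolanone.

Step 10
Reactants: 15 hydroxy carbonate
Product: 16 (4S,5S)-5-[(1E)-4-[(tert-butyldimethylsilyl)oxy]but-1-en-1-yl]-4-[(1R,4Z,7E)-1-[(tert-butyldimethylsilyl)oxy]-8-iodo-4-methylnona-4,7-dien-1-yl]-4-methyl-1,3-dioxolan-2-one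
Conditions: TBSOTf, 2,6-lutidine, CH2Cl2, −78 → 0 °C
Reagents that add atoms: tert-butyldimethylsilyl trifluoromethanesulfonate, CC(C)(C)[Si](C)(C)OS(=O)(=O)C(F)(F)F
Why: Silylation with the silyl triflate protects the hindered C11 hydroxyl for the organotitanium, enolate and oxidation steps without affecting the carbonate.

Step 11
Reactants: 16 cyclic carbonate
Product: 18 (4S,7S)-4-[2-[(tert-butyldimethylsilyl)oxy]ethyl]-7-[(1R,4Z,7E)-1-[(tert-butyldimethylsilyl)oxy]-8-iodo-4-methylnona-4,7-dien-1-yl]-7-methyl-4,7-dihydrooxepin-2(3H)-one, via ketene acetal 17 (not isolated)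
Conditions: Cp2TiMe2 (2.5 equiv), toluene, 105 °C, dark
Reagents that add atoms: dimethyltitanocene, C[Ti](C)(C1C=CC=C1)C1C=CC=C1
Why: Thermolysis of Cp2TiMe2 gives the titanium methylidene, which turns the carbonate C=O into the exocyclic C14=C15 bond of 2-methylene-1,3-dioxolane 17 (carbonyl methylenation). 17 is an allyl vinyl ether (C15=C14–O–C17–C16=C1) and undergoes a Claisen rearrangement under the same conditions, forming C1–C15 and breaking the temporary C17–O bond, whose oxygen becomes the lactone carbonyl; the closest known reaction type is the methylenation/Claisen ring expansion of alkenyl-substituted cyclic carbonates and ketene acetals to medium-ring lactones. The oxepanone is closed by a two-atom ring expansion of the five-membered ring ([3,3] shift joining the two exocyclic termini), and only a chair-like, bicyclo[3.2.1]-type transition state can give the cis C16=C17 alkene that a seven-membered ring requires. In that transition state the C17–C12 bond is axial and the C2 substituent of the (E)-alkene equatorial, so the bond to C15 forms on the alkene face from which oxygen leaves: (S)-C17 is transferred to (S)-C1, with C2 trans to the C11 chain on C12. The step needs complete suprafacial chirality transfer and chemoselective methylenation of the carbonate; the first is secured by the (E) geometry from the hydroboration and the defined C17 carbinol, the second by the absence of any other carbonyl group and by limiting the reagent so that the lactone formed is not methylenated in turn.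

Step 12
Reactants: 18 unsaturated lactone
Product: 19 (4S,7S)-4-[2-[(tert-butyldimethylsilyl)oxy]ethyl]-7-[(1R,4Z,7E)-1-[(tert-butyldimethylsilyl)oxy]-8-iodo-4-methylnona-4,7-dien-1-yl]-7-methyloxepan-2-one
Conditions: 2-nitrobenzenesulfonylhydrazide, Et3N, CH2Cl2, rt
Reagents that add atoms: none
Why: Diimide generated in situ should reduce the cis-disubstituted ring alkene much faster than the trisubstituted C7=C8 alkene or the iodoalkene, removing the unsaturation left by the rearrangement without touching C–I.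

Step 13
Reactants: 19 saturated lactone
Product: 23 (4S,7S)-4-[2-[(tert-butyldimethylsilyl)oxy]ethyl]-7-[(1R,4Z,7E)-1-[(tert-butyldimethylsilyl)oxy]-8-iodo-4-methylnona-4,7-dien-1-yl]-7-methyl-3-methylideneoxepan-2-one, via lithium enolate 20 (not isolated), via Mannich base 21 (not isolated), via ammonium iodide 22 (not isolated)
Conditions: LiN(iPr)2, THF, −78 °C; CH2=NMe2+ I−, −78 °C → rt; MeI, MeOH, rt; aq. NaHCO3, CH2Cl2, rt
Reagents that add atoms: dimethyl(methylidene)ammonium iodide, C=[N+](C)C.[I-]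
Why: Mannich reaction of the lactone enolate with the iminium salt, N-methylation and Hofmann-type elimination is the standard α-methylenation of lactones; C15 is the only enolisable position and C1 is not affected.

Step 14
Reactants: 23 α-methylene lactone
Product: 24 (4S,7S)-4-(2-hydroxyethyl)-7-[(1R,4Z,7E)-1-[(tert-butyldimethylsilyl)oxy]-8-iodo-4-methylnona-4,7-dien-1-yl]-7-methyl-3-methylideneoxepan-2-one
Conditions: PPTS (cat.), EtOH, rt
Reagents that add atoms: none
Why: Acid-catalysed solvolysis removes the unhindered primary silyl ether far faster than the secondary one at C11, which is shielded by the adjacent quaternary carbon.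

Step 15
Reactants: 24 primary alcohol
Product: 25 2-[(4S,7S)-7-[(1R,4Z,7E)-1-[(tert-butyldimethylsilyl)oxy]-8-iodo-4-methylnona-4,7-dien-1-yl]-7-methyl-3-methylidene-2-oxooxepan-4-yl]acetaldehyde
Conditions: TEMPO (10 mol%), PhI(OAc)2, CH2Cl2, rt
Reagents that add atoms: none
Why: Nitroxyl-catalysed oxidation gives the aldehyde (C3) under neutral conditions that leave the enoate, the skipped diene and the iodoalkene untouched.

Step 16
Reactants: 25 iodo aldehyde
Product: 26 (1S,4E,7Z,11R,12S)-11-[(tert-butyldimethylsilyl)oxy]-3-hydroxy-4,8,12-trimethyl-15-methylidene-13-oxabicyclo[10.3.2]heptadeca-4,7-dien-14-one (both C3 epimers)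
Conditions: CrCl2 (10 equiv), NiCl2 (2 mol%), DMSO/THF, rt, 0.002 M, slow addition
Reagents that add atoms: none
Why: Nozaki–Hiyama–Kishi reaction: oxidative addition of the alkenyl iodide to zerovalent nickel, transmetalation to trivalent chromium and chemoselective addition to the aldehyde close the 14-membered carbocycle at C3–C4 with retention of the (E)-C4=C5 geometry; the C3 configuration is not relied upon, because it is reset in steps 17 and 18.

Step 17
Reactants: 26 macrocyclic allylic alcohol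
Product: 27 (1S,4E,7Z,11R,12S)-11-[(tert-butyldimethylsilyl)oxy]-4,8,12-trimethyl-15-methylidene-13-oxabicyclo[10.3.2]heptadeca-4,7-diene-3,14-dione
Conditions: Dess–Martin periodinane, CH2Cl2, 0 °C
Reagents that add atoms: none
Why: Dess–Martin oxidation converts both C3 epimers into one enone under non-basic conditions, which should not move the C7=C8 alkene into conjugation.

Step 18
Reactants: 27 macrocyclic enone
Product: 28 (1S,3R,4E,7Z,11R,12S)-11-[(tert-butyldimethylsilyl)oxy]-3-hydroxy-4,8,12-trimethyl-15-methylidene-13-oxabicyclo[10.3.2]heptadeca-4,7-dien-14-one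
Conditions: (S)-2-methyl-CBS-oxazaborolidine (20 mol%), catecholborane, toluene, −78 °C
Reagents that add atoms: none
Why: Corey–Bakshi–Shibata reduction: the ketone binds with the larger 2-substituted alkenyl group away from the catalyst, so the (S)-oxazaborolidine should deliver hydride to give the (3R) allylic alcohol by 1,2-reduction, and catecholborane does not reduce the lactone enoate at this temperature.

Step 19
Reactants: 28 (3R)-allylic alcohol
Product: 29 (1S,3R,4E,7Z,11R,12S)-11-[(tert-butyldimethylsilyl)oxy]-4,8,12-trimethyl-15-methylidene-14-oxo-13-oxabicyclo[10.3.2]heptadeca-4,7-dien-3-yl acetate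
Conditions: Ac2O, DMAP (cat.), pyridine, CH2Cl2, 0 °C
Reagents that add atoms: acetic anhydride, CC(=O)OC(C)=O
Why: Nucleophile-catalysed acylation of the only free hydroxyl gives the allylic acetate with retention at C3.

Step 20
Reactants: 29 silyl-protected acetate
Product: 30 (1S,3R,4E,7Z,11R,12S)-11-hydroxy-4,8,12-trimethyl-15-methylidene-14-oxo-13-oxabicyclo[10.3.2]heptadeca-4,7-dien-3-yl acetate (CNP0344673.1)
Conditions: HF·pyridine, pyridine, THF, 0 °C → rt
Reagents that add atoms: none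
Why: Buffered fluoride-mediated desilylation frees the C11 hydroxyl without cleaving the allylic acetate or adding to the α-methylene lactone.

## Compound list

1 | nerol, (2Z)-3,7-dimethylocta-2,6-dien-1-ol | CC(C)=CCC/C(C)=C\CO | starting material
2 | neryl chloride, (2Z)-1-chloro-3,7-dimethylocta-2,6-diene | CC(C)=CCC/C(C)=C\CCl | intermediate
3 | prop-1-yn-1-ylmagnesium bromide | CC#C[Mg]Br | starting material
4 | (5Z)-6,10-dimethylundeca-5,9-dien-2-yne | CC#CC/C=C(/C)CCC=C(C)C | intermediate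
5 | chlorobis(cyclopentadienyl)[(2E,5Z)-6,10-dimethylundeca-2,5,9-trien-2-yl]zirconium (not isolated) | C/C(=C\C/C=C(/C)CCC=C(C)C)[Zr](Cl)(C1C=CC=C1)C1C=CC=C1 | intermediate
6 | (2E,5Z)-2-iodo-6,10-dimethylundeca-2,5,9-triene | C/C(I)=C\C/C=C(/C)CCC=C(C)C | intermediate
7 | (2E,6Z,9E)-10-iodo-2,6-dimethylundeca-2,6,9-trien-1-ol | OC/C(C)=C/CC/C(C)=C\C/C=C(\C)I | intermediate
8 | [(2R,3R)-3-[(3Z,6E)-7-iodo-3-methylocta-3,6-dien-1-yl]-2-methyloxiran-2-yl]methanol | OC[C@@]1(C)O[C@@H]1CC/C(C)=C\C/C=C(\C)I | intermediate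
9 | (2S,3R)-3-[(3Z,6E)-7-iodo-3-methylocta-3,6-dien-1-yl]-2-methyloxirane-2-carbaldehyde | O=C[C@@]1(C)O[C@@H]1CC/C(C)=C\C/C=C(\C)I | intermediate
10 | tert-butyl(but-3-yn-1-yloxy)dimethylsilane | C#CCCO[Si](C)(C)C(C)(C)C | starting material
11 | [(1E)-4-[(tert-butyldimethylsilyl)oxy]but-1-en-1-yl]dicyclohexylborane (not isolated) | CC(C)(C)[Si](C)(C)OCC/C=C/B(C1CCCCC1)C1CCCCC1 | intermediate
12 | [(1E)-4-[(tert-butyldimethylsilyl)oxy]but-1-en-1-yl](methyl)zinc (not isolated) | CC(C)(C)[Si](C)(C)OCC/C=C/[Zn]C | intermediate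
13 | (1S,2E)-5-[(tert-butyldimethylsilyl)oxy]-1-[(2R,3R)-3-[(3Z,6E)-7-iodo-3-methylocta-3,6-dien-1-yl]-2-methyloxiran-2-yl]pent-2-en-1-ol | CC(C)(C)[Si](C)(C)OCC/C=C/[C@H](O)[C@@]1(C)O[C@@H]1CC/C(C)=C\C/C=C(\C)I | intermediate
14 | tert-butyl (1S,2E)-5-[(tert-butyldimethylsilyl)oxy]-1-[(2S,3R)-3-[(3Z,6E)-7-iodo-3-methylocta-3,6-dien-1-yl]-2-methyloxiran-2-yl]pent-2-en-1-yl carbonate | CC(C)(C)[Si](C)(C)OCC/C=C/[C@H](OC(=O)OC(C)(C)C)[C@@]1(C)O[C@@H]1CC/C(C)=C\C/C=C(\C)I | intermediate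
15 | (4R,5S)-5-[(1E)-4-[(tert-butyldimethylsilyl)oxy]but-1-en-1-yl]-4-[(1R,4Z,7E)-1-hydroxy-8-iodo-4-methylnona-4,7-dien-1-yl]-4-methyl-1,3-dioxolan-2-one | CC(C)(C)[Si](C)(C)OCC/C=C/[C@@H]1OC(=O)O[C@]1(C)[C@H](O)CC/C(C)=C\C/C=C(\C)I | intermediate
16 | (4S,5S)-5-[(1E)-4-[(tert-butyldimethylsilyl)oxy]but-1-en-1-yl]-4-[(1R,4Z,7E)-1-[(tert-butyldimethylsilyl)oxy]-8-iodo-4-methylnona-4,7-dien-1-yl]-4-methyl-1,3-dioxolan-2-one | CC(C)(C)[Si](C)(C)OCC/C=C/[C@@H]1OC(=O)O[C@]1(C)[C@H](O[Si](C)(C)C(C)(C)C)CC/C(C)=C\C/C=C(\C)I | intermediate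
17 | (4S,5S)-5-[(1E)-4-[(tert-butyldimethylsilyl)oxy]but-1-en-1-yl]-4-[(1R,4Z,7E)-1-[(tert-butyldimethylsilyl)oxy]-8-iodo-4-methylnona-4,7-dien-1-yl]-4-methyl-2-methylidene-1,3-dioxolane (not isolated) | CC(C)(C)[Si](C)(C)OCC/C=C/[C@@H]1OC(=C)O[C@]1(C)[C@H](O[Si](C)(C)C(C)(C)C)CC/C(C)=C\C/C=C(\C)I | intermediate
18 | (4S,7S)-4-[2-[(tert-butyldimethylsilyl)oxy]ethyl]-7-[(1R,4Z,7E)-1-[(tert-butyldimethylsilyl)oxy]-8-iodo-4-methylnona-4,7-dien-1-yl]-7-methyl-4,7-dihydrooxepin-2(3H)-one | O=C1C[C@H](CCO[Si](C)(C)C(C)(C)C)C=C[C@](C)(O1)[C@H](O[Si](C)(C)C(C)(C)C)CC/C(C)=C\C/C=C(\C)I | intermediate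
19 | (4S,7S)-4-[2-[(tert-butyldimethylsilyl)oxy]ethyl]-7-[(1R,4Z,7E)-1-[(tert-butyldimethylsilyl)oxy]-8-iodo-4-methylnona-4,7-dien-1-yl]-7-methyloxepan-2-one | O=C1C[C@H](CCO[Si](C)(C)C(C)(C)C)CC[C@](C)(O1)[C@H](O[Si](C)(C)C(C)(C)C)CC/C(C)=C\C/C=C(\C)I | intermediate
20 | lithium enolate of 19 (not isolated) | [Li+].[O-]C1=C[C@H](CCO[Si](C)(C)C(C)(C)C)CC[C@](C)(O1)[C@H](O[Si](C)(C)C(C)(C)C)CC/C(C)=C\C/C=C(\C)I | intermediate
21 | 3-[(dimethylamino)methyl] derivative of 19, both C3 epimers (not isolated) | CN(C)CC1C(=O)O[C@@](C)(CC[C@H]1CCO[Si](C)(C)C(C)(C)C)[C@H](O[Si](C)(C)C(C)(C)C)CC/C(C)=C\C/C=C(\C)I | intermediate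
22 | trimethylammonium iodide formed from 21 (not isolated) | C[N+](C)(C)CC1C(=O)O[C@@](C)(CC[C@H]1CCO[Si](C)(C)C(C)(C)C)[C@H](O[Si](C)(C)C(C)(C)C)CC/C(C)=C\C/C=C(\C)I.[I-] | intermediate
23 | (4S,7S)-4-[2-[(tert-butyldimethylsilyl)oxy]ethyl]-7-[(1R,4Z,7E)-1-[(tert-butyldimethylsilyl)oxy]-8-iodo-4-methylnona-4,7-dien-1-yl]-7-methyl-3-methylideneoxepan-2-one | C=C1C(=O)O[C@@](C)(CC[C@H]1CCO[Si](C)(C)C(C)(C)C)[C@H](O[Si](C)(C)C(C)(C)C)CC/C(C)=C\C/C=C(\C)I | intermediate
24 | (4S,7S)-4-(2-hydroxyethyl)-7-[(1R,4Z,7E)-1-[(tert-butyldimethylsilyl)oxy]-8-iodo-4-methylnona-4,7-dien-1-yl]-7-methyl-3-methylideneoxepan-2-one | C=C1C(=O)O[C@@](C)(CC[C@H]1CCO)[C@H](O[Si](C)(C)C(C)(C)C)CC/C(C)=C\C/C=C(\C)I | intermediate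
25 | 2-[(4S,7S)-7-[(1R,4Z,7E)-1-[(tert-butyldimethylsilyl)oxy]-8-iodo-4-methylnona-4,7-dien-1-yl]-7-methyl-3-methylidene-2-oxooxepan-4-yl]acetaldehyde | C=C1C(=O)O[C@@](C)(CC[C@H]1CC=O)[C@H](O[Si](C)(C)C(C)(C)C)CC/C(C)=C\C/C=C(\C)I | intermediate
26 | (1S,4E,7Z,11R,12S)-11-[(tert-butyldimethylsilyl)oxy]-3-hydroxy-4,8,12-trimethyl-15-methylidene-13-oxabicyclo[10.3.2]heptadeca-4,7-dien-14-one, both C3 epimers | C=C1C(=O)O[C@@]2(C)CC[C@H]1CC(O)/C(C)=C/C/C=C(/C)CC[C@H]2O[Si](C)(C)C(C)(C)C | intermediate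
27 | (1S,4E,7Z,11R,12S)-11-[(tert-butyldimethylsilyl)oxy]-4,8,12-trimethyl-15-methylidene-13-oxabicyclo[10.3.2]heptadeca-4,7-diene-3,14-dione | C=C1C(=O)O[C@@]2(C)CC[C@H]1CC(=O)/C(C)=C/C/C=C(/C)CC[C@H]2O[Si](C)(C)C(C)(C)C | intermediate
28 | (1S,3R,4E,7Z,11R,12S)-11-[(tert-butyldimethylsilyl)oxy]-3-hydroxy-4,8,12-trimethyl-15-methylidene-13-oxabicyclo[10.3.2]heptadeca-4,7-dien-14-one | C=C1C(=O)O[C@@]2(C)CC[C@H]1C[C@@H](O)/C(C)=C/C/C=C(/C)CC[C@H]2O[Si](C)(C)C(C)(C)C | intermediate
29 | (1S,3R,4E,7Z,11R,12S)-11-[(tert-butyldimethylsilyl)oxy]-4,8,12-trimethyl-15-methylidene-14-oxo-13-oxabicyclo[10.3.2]heptadeca-4,7-dien-3-yl acetate | C=C1C(=O)O[C@@]2(C)CC[C@H]1C[C@@H](OC(C)=O)/C(C)=C/C/C=C(/C)CC[C@H]2O[Si](C)(C)C(C)(C)C | intermediate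
30 | (1S,3R,4E,7Z,11R,12S)-11-hydroxy-4,8,12-trimethyl-15-methylidene-14-oxo-13-oxabicyclo[10.3.2]heptadeca-4,7-dien-3-yl acetate (CNP0344673.1) | C=C1C(=O)O[C@@]2(C)CC[C@H]1C[C@@H](OC(C)=O)/C(C)=C/C/C=C(/C)CC[C@H]2O | target

## Step count and risks

Total step count: 20. Longest linear sequence: 20 steps (nerol 1 → 30; 3 and 10 are purchased).

Steps most likely to fail:

**Step 11 (methylenation/Claisen ring expansion).**
- What may go wrong: the titanium methylidene may methylenate the lactone as it forms, or the [3,3] shift next to the fully substituted C12 may be slower than decomposition of the ketene acetal.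
- Fallback: form C1–C15 by an unstrained acyclic Ireland–Claisen rearrangement and close the lactone afterwards by epoxide opening. It sets out from 9 and comes back at 19.
- From aldehyde 9, the alkenylzinc addition of step 7 is run with (+)-MIB to give the C17-epimeric (1R)-allylic alcohol F1. The epimer is needed because the open-chain chair transition state carries the oxirane carbon equatorial, not axial as in step 11.
- Ac2O/DMAP/pyridine gives acetate F2.
- LiN(iPr)2 and Me3SiCl in THF (−78 °C → rt) give silyl ketene acetal F3, which rearranges to trimethylsilyl ester F4; aqueous acid then gives carboxylic acid F5 with (S)-C1 and an (E)-C16=C17 alkene.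
- Diimide reduction as in step 12 gives saturated epoxy acid F6.
- Camphorsulfonic acid (cat.) in CH2Cl2 closes the ring by 7-exo attack of the carboxyl group on the tertiary oxirane carbon C12 with inversion, giving hydroxy lactone F7.
- TBSOTf/2,6-lutidine then gives 19.

**Step 7 (catalytic asymmetric alkenylzinc addition).**
- What may go wrong: poor facial selectivity if the inherent bias of the epoxy aldehyde opposes the ligand, or opening of the epoxide by Lewis-acidic zinc species.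
- Fallback: set C17 by reagent-controlled reduction of an ynone. It sets out from 9 (with 10) and comes back at 13.
- The lithium acetylide of 10 (n-BuLi, THF, −78 °C) adds to 9 to give propargylic alcohol F8 as both C17 epimers.
- Dess–Martin oxidation gives ynone F9.
- Reduction with (R)-2-methyl-CBS-oxazaborolidine/catecholborane (alkynyl as the small group) gives (1S)-propargylic alcohol F10.
- Trans-hydrosilylation with [Cp*Ru(MeCN)3]PF6 and (EtO)3SiH in CH2Cl2 gives (Z)-alkenylsilane F11.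
- Protodesilylation with AgF in THF/MeOH/H2O gives 13.

**Step 16 (Ni/Cr macrocyclisation).**
- What may go wrong: intermolecular coupling to oligomers may outrun ring closure, or divalent chromium may reduce the aldehyde or engage the exocyclic enoate.
- Fallback: close the same C3–C4 bond as a ketone synthesis by intramolecular Stille acylation. It sets out from 23 and comes back at 27, so step 17 is bypassed as well.
- Pd(PPh3)4 and Me3SnSnMe3 in toluene at 80 °C convert 23 into alkenylstannane F12.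
- HF·pyridine/pyridine gives primary alcohol F13.
- Dess–Martin oxidation gives aldehyde F14, and NaClO2/NaH2PO4/2-methylbut-2-ene gives carboxylic acid F15.
- 1-Chloro-N,N,2-trimethylprop-1-en-1-amine gives acid chloride F16 (not isolated).
- F16 is added slowly to Pd2(dba)3/tri(2-furyl)phosphine in toluene at 70 °C at high dilution; zerovalent palladium couples the acyl chloride with the alkenylstannane with retention to give enone 27.

## Further compounds

F1 | step 11 | (1R,2E)-5-[(tert-butyldimethylsilyl)oxy]-1-[(2R,3R)-3-[(3Z,6E)-7-iodo-3-methylocta-3,6-dien-1-yl]-2-methyloxiran-2-yl]pent-2-en-1-ol | CC(C)(C)[Si](C)(C)OCC/C=C/[C@@H](O)[C@@]1(C)O[C@@H]1CC/C(C)=C\C/C=C(\C)I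
F2 | step 11 | (1R,2E)-5-[(tert-butyldimethylsilyl)oxy]-1-[(2S,3R)-3-[(3Z,6E)-7-iodo-3-methylocta-3,6-dien-1-yl]-2-methyloxiran-2-yl]pent-2-en-1-yl acetate | CC(C)(C)[Si](C)(C)OCC/C=C/[C@@H](OC(C)=O)[C@@]1(C)O[C@@H]1CC/C(C)=C\C/C=C(\C)I
F3 | step 11 | 1-[(trimethylsilyl)oxy]ethenyl ether of F1 (silyl ketene acetal, not isolated) | CC(C)(C)[Si](C)(C)OCC/C=C/[C@@H](OC(=C)O[Si](C)(C)C)[C@@]1(C)O[C@@H]1CC/C(C)=C\C/C=C(\C)I
F4 | step 11 | trimethylsilyl ester of F5 (not isolated) | C[Si](C)(C)OC(=O)C[C@H](CCO[Si](C)(C)C(C)(C)C)/C=C/[C@@]1(C)O[C@@H]1CC/C(C)=C\C/C=C(\C)I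
F5 | step 11 | (3S,4E)-3-[2-[(tert-butyldimethylsilyl)oxy]ethyl]-5-[(2R,3R)-3-[(3Z,6E)-7-iodo-3-methylocta-3,6-dien-1-yl]-2-methyloxiran-2-yl]pent-4-enoic acid | OC(=O)C[C@H](CCO[Si](C)(C)C(C)(C)C)/C=C/[C@@]1(C)O[C@@H]1CC/C(C)=C\C/C=C(\C)I
F6 | step 11 | (3S)-3-[2-[(tert-butyldimethylsilyl)oxy]ethyl]-5-[(2R,3R)-3-[(3Z,6E)-7-iodo-3-methylocta-3,6-dien-1-yl]-2-methyloxiran-2-yl]pentanoic acid | OC(=O)C[C@H](CCO[Si](C)(C)C(C)(C)C)CC[C@@]1(C)O[C@@H]1CC/C(C)=C\C/C=C(\C)I
F7 | step 11 | (4S,7S)-4-[2-[(tert-butyldimethylsilyl)oxy]ethyl]-7-[(1R,4Z,7E)-1-hydroxy-8-iodo-4-methylnona-4,7-dien-1-yl]-7-methyloxepan-2-one | O=C1C[C@H](CCO[Si](C)(C)C(C)(C)C)CC[C@](C)(O1)[C@H](O)CC/C(C)=C\C/C=C(\C)I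
F8 | step 7 | 5-[(tert-butyldimethylsilyl)oxy]-1-[(2R,3R)-3-[(3Z,6E)-7-iodo-3-methylocta-3,6-dien-1-yl]-2-methyloxiran-2-yl]pent-2-yn-1-ol, both C1 epimers | CC(C)(C)[Si](C)(C)OCCC#CC(O)[C@@]1(C)O[C@@H]1CC/C(C)=C\C/C=C(\C)I
F9 | step 7 | 5-[(tert-butyldimethylsilyl)oxy]-1-[(2S,3R)-3-[(3Z,6E)-7-iodo-3-methylocta-3,6-dien-1-yl]-2-methyloxiran-2-yl]pent-2-yn-1-one | CC(C)(C)[Si](C)(C)OCCC#CC(=O)[C@@]1(C)O[C@@H]1CC/C(C)=C\C/C=C(\C)I
F10 | step 7 | (1S)-5-[(tert-butyldimethylsilyl)oxy]-1-[(2R,3R)-3-[(3Z,6E)-7-iodo-3-methylocta-3,6-dien-1-yl]-2-methyloxiran-2-yl]pent-2-yn-1-ol | CC(C)(C)[Si](C)(C)OCCC#C[C@H](O)[C@@]1(C)O[C@@H]1CC/C(C)=C\C/C=C(\C)I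
F11 | step 7 | (1S,2Z)-5-[(tert-butyldimethylsilyl)oxy]-1-[(2R,3R)-3-[(3Z,6E)-7-iodo-3-methylocta-3,6-dien-1-yl]-2-methyloxiran-2-yl]-3-(triethoxysilyl)pent-2-en-1-ol | CC(C)(C)[Si](C)(C)OCC/C(=C/[C@H](O)[C@@]1(C)O[C@@H]1CC/C(C)=C\C/C=C(\C)I)[Si](OCC)(OCC)OCC
F12 | step 16 | (4S,7S)-4-[2-[(tert-butyldimethylsilyl)oxy]ethyl]-7-[(1R,4Z,7E)-1-[(tert-butyldimethylsilyl)oxy]-4-methyl-8-(trimethylstannyl)nona-4,7-dien-1-yl]-7-methyl-3-methylideneoxepan-2-one | C=C1C(=O)O[C@@](C)(CC[C@H]1CCO[Si](C)(C)C(C)(C)C)[C@H](O[Si](C)(C)C(C)(C)C)CC/C(C)=C\C/C=C(\C)[Sn](C)(C)C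
F13 | step 16 | (4S,7S)-4-(2-hydroxyethyl)-7-[(1R,4Z,7E)-1-[(tert-butyldimethylsilyl)oxy]-4-methyl-8-(trimethylstannyl)nona-4,7-dien-1-yl]-7-methyl-3-methylideneoxepan-2-one | C=C1C(=O)O[C@@](C)(CC[C@H]1CCO)[C@H](O[Si](C)(C)C(C)(C)C)CC/C(C)=C\C/C=C(\C)[Sn](C)(C)C
F14 | step 16 | 2-[(4S,7S)-7-[(1R,4Z,7E)-1-[(tert-butyldimethylsilyl)oxy]-4-methyl-8-(trimethylstannyl)nona-4,7-dien-1-yl]-7-methyl-3-methylidene-2-oxooxepan-4-yl]acetaldehyde | C=C1C(=O)O[C@@](C)(CC[C@H]1CC=O)[C@H](O[Si](C)(C)C(C)(C)C)CC/C(C)=C\C/C=C(\C)[Sn](C)(C)C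
F15 | step 16 | 2-[(4S,7S)-7-[(1R,4Z,7E)-1-[(tert-butyldimethylsilyl)oxy]-4-methyl-8-(trimethylstannyl)nona-4,7-dien-1-yl]-7-methyl-3-methylidene-2-oxooxepan-4-yl]acetic acid | C=C1C(=O)O[C@@](C)(CC[C@H]1CC(O)=O)[C@H](O[Si](C)(C)C(C)(C)C)CC/C(C)=C\C/C=C(\C)[Sn](C)(C)C
F16 | step 16 | acid chloride of F15 (not isolated) | C=C1C(=O)O[C@@](C)(CC[C@H]1CC(Cl)=O)[C@H](O[Si](C)(C)C(C)(C)C)CC/C(C)=C\C/C=C(\C)[Sn](C)(C)C
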